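- You are asked how much of the substrate has reacted at the end of grey and of ochre, two flasks that differ in reagent.

all flasks: substrate 0.30 M; free catalyst 0.58 mol%

| run | reagent | remark | time |
|---|---|---|---|
| summer | 0.51 equiv | run made earlier |  |
| midnight | 0.73 equiv | run made earlier |  |
| grey | 0.500 equiv |  | 25 min |
| ochre | 1.00 equiv |  | 25 min |

- summer (time / min: substrate / %, product / %): 2.00: 91.7, 7.7; 6.00: 77.0, 23.3; 12.0: 57.0, 43.4; 20.0: 48.8, 51.0; 25.0: 49.3, 50.7
- midnight (time / min: substrate / %, product / %): 2.00: 92.0, 7.3; 4.00: 84.3, 15.1; 8.00: 68.6, 30.7; 12.0: 56.2, 42.8; 25.0: 27.4, 73.3

(scatter of a reading: 0.5 percentage points)

1. part of the substrate that has reacted at the end, grey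
2. part of the substrate that has reacted at the end, ochre
3. what raising the equivalents of reagent from its lowest to its highest value here does to the part of the substrate that has reacted (changes below 5 percentage points count as none) (it falls / no change / it rises)



- Summer levels off at 50.7% product with 0.51 equiv of reagent, so read one reagent per substrate reacted: in a flask with under one equivalent, reagent is the limiting reagent, and its equivalents give the level.
- Before that level the reagent charge hardly shows: at 12.0 min the substrate readings of summer and midnight differ by 0.8 percentage points, with a scatter of 0.5 points per reading. So grey and ochre should share one curve until grey levels off.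
- To draw that curve, let s be the fraction of substrate left and x the fraction reacted. Averaging the two runs gives s = 91.9% at 2.00 min and 56.6% at 12.0 min.
- The first-order constant ln(s)/t, taken positive, climbs from 0.0422 /min to 0.0474 /min, so the rate falls less than in proportion to s: the order reads below one. I therefore take ds/dt = −V s/(K + s).
- Integrated, this gives x − K ln s = V t, so the reach time, the time needed to react a fraction x, is (x − K ln s)/V. The two averages give K = 0.931 and the clock speed V = 0.0803 /min, both rough readings.
- The curve starts with slope 0.0416 /min. Grey's knee comes at the reach time for its level, 14.3 min, earlier than the end, so I expect grey flat at 0.500 equiv of the charge, which is 50% reacted.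
- Ochre has no knee before the end. On this curve I expect it to pass midnight's final 73.3% at 24.4 min, and the remaining minutes at the local slope carry it to 74.3%.
- The forecast gave 50% for grey and 74.5% for ochre, so it rises, on the ground that “the rate does not depend on reagent”.
- The flasks give 50.0% for grey and 73.8% for ochre, so it rises, by 24 points.

    reagent + free catalyst → catalyst intermediate A (k = 20000 /M/min)
    catalyst intermediate A → catalyst intermediate B (k = 140 /min)
    catalyst intermediate B → by-product + catalyst intermediate C (k = 43.0 /min)
    substrate + catalyst intermediate C ⇌ catalyst intermediate D (K = 2.90 /M, k = 110 /M/min)
    catalyst intermediate D → free catalyst + product (k = 28.0 /min)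
    reagent + by-product ⇌ idle adduct, settled at all times (K = 5.90 /M)

- The gap of 24 points between grey and ochre comes from the difference in equivalents of reagent. Grey halts at 50.0% with 0% of its reagent free, because its reagent is consumed, which is one part of the story: with that consumption taken away, the same flask reaches 73.9%. Ochre still has 12.3% of its reagent free at the end, and the reach time for 73.8% is 24.7 min, against the 25 min it ran. For a neighbour flask, ochre's recipe with 0.600 equiv of reagent, the reach time for its level is 18.1 min, and at the end that flask stands at 60.0% with 0% of its reagent left.

Readings and results are calculated on assumed constants, and the scatter is random.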